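**Strategy.** The target is cut between the methylene-bearing alkene carbon on the cyclohexane and the adjacent side-chain carbinol carbon (C8). The key step exploits the 2-substituted allylic alcohol unit, ring CH–C(=CH2)–CH(O)–CH2–epoxide. A ligand-controlled Ni/Cr (Nozaki–Hiyama–Kishi) coupling adds a ring alkenyl triflate, already carrying the chlorohydrin, acetate and angelate, to an (S)-β,γ-epoxy aldehyde. This forms the C–C bond and the C8 stereocentre in one operation. The triflate comes from (S)-carvone, whose isopropenyl group is degraded to an acetyl group and enol-triflated early. The aldehyde comes from 4-methylpent-3-en-1-ol by Shi epoxidation. One angeloylation finishes the synthesis.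

Key step: step 13

Remark: ring atoms are numbered as in carvone (C1 former carbonyl carbon, C2 methyl-bearing carbon, C3, C4 ring CH2, C5 carbon bearing the side chain, C6); β is the ring face of the C5 side chain, α the opposite face; C8 is the side-chain carbinol carbon. It is assumed that the antipode of the oxazoline–sulfonamide ligand that directs the alkenyl group to the Re face of aldehyde 17 is selected for step 13 (both antipodes derive from D- or L-valinol).

**Step 1**
Reactants: 1 (S)-(+)-carvone
Product: 3 trans-6-hydroxycarvone (6α-OH), via sodium dienolate 2 (not isolated)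
Conditions: NaHMDS, THF, −78 °C; then 2-(phenylsulfonyl)-3-phenyloxaziridine, −78 °C; aq. NH4Cl
Reagents that add atoms: 2-(phenylsulfonyl)-3-phenyloxaziridine, O=S(=O)(c1ccccc1)N1OC1c1ccccc1
Why: Kinetic α′-deprotonation at C6 gives the cross-conjugated dienolate, which the N-sulfonyloxaziridine should hydroxylate (enolate oxidation) on the face opposite the C5 isopropenyl group, setting the 6α (trans) hydroxyl.

**Step 2**
Reactants: 3 trans-6-hydroxycarvone
Product: 4 6α-(tert-butyldimethylsilyloxy)carvone
Conditions: TBSCl, imidazole, DMF, rt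
Reagents that add atoms: tert-butyldimethylsilyl chloride, CC(C)(C)[Si](C)(C)Cl
Why: Standard silylation of the α-ketol, which masks the hydroxyl and sterically shields C6–H for the enolate chemistry of step 4 without touching a stereocentre.

**Step 3**
Reactants: 4 6α-(tert-butyldimethylsilyloxy)carvone
Product: 6 5β-acetyl-6α-(tert-butyldimethylsilyloxy)-2-methylcyclohex-2-en-1-one, via ozonide 5 (not isolated)
Conditions: O3, CH2Cl2, −78 °C (dye end-point); then PPh3, −78 °C to rt
Reagents that add atoms: ozone, [O-][O+]=O
Why: Ozonolysis with reductive work-up should cleave the electron-rich 1,1-disubstituted alkene selectively, because the electron-poor trisubstituted enone alkene reacts far more slowly with ozone.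

**Step 4**
Reactants: 6 5β-acetyl-6α-(tert-butyldimethylsilyloxy)-2-methylcyclohex-2-en-1-one
Product: 8 5β-[1-(trifluoromethanesulfonyloxy)vinyl]-6α-(tert-butyldimethylsilyloxy)-2-methylcyclohex-2-en-1-one, via potassium enolate 7 (not isolated)
Conditions: KHMDS, THF, −78 °C; then PhNTf2, −78 °C
Reagents that add atoms: N-phenylbis(trifluoromethanesulfonimide), O=S(=O)(N(c1ccccc1)S(=O)(=O)C(F)(F)F)C(F)(F)F
Why: Kinetic enol triflate formation: the bulky amide should remove a proton from the unhindered acetyl CH3 rather than from the methine C5–H, the silyloxy-shielded tertiary C6–H or the vinylogous positions, and O-sulfonylation of the terminal enolate gives the 2-triflyloxy-1-alkene.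

**Step 5**
Reactants: 8 the silyl-protected alkenyl triflate
Product: 9 5β-[1-(trifluoromethanesulfonyloxy)vinyl]-6α-hydroxy-2-methylcyclohex-2-en-1-one
Conditions: HF·pyridine, pyridine/THF, 0 °C to rt
Reagents that add atoms: none
Why: Buffered fluoride desilylation should free the 6α-hydroxyl while the enol triflate and the enone are inert to these conditions.

**Step 6**
Reactants: 9 the 6α-hydroxy enone
Product: 10 6β-acetoxy-5β-[1-(trifluoromethanesulfonyloxy)vinyl]-2-methylcyclohex-2-en-1-one
Conditions: PPh3, DIAD, AcOH, THF, 0 °C to rt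
Reagents that add atoms: acetic acid, CC(=O)O
Why: Mitsunobu reaction: SN2 attack of acetate on the carbonyl-activated oxyphosphonium should invert C6 to the 6β (cis) configuration and install the acetate of the target, and the equatorial leaving group has no antiperiplanar hydrogen for elimination.

**Step 7**
Reactants: 10 the 6β-acetoxy enone
Product: 11 6β-acetoxy-2-methyl-5β-[1-(trifluoromethanesulfonyloxy)vinyl]cyclohex-2-en-1β-ol
Conditions: NaBH4, CeCl3·7H2O, MeOH, −78 °C; AcOH quench at −78 °C
Reagents that add atoms: none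
Why: Luche 1,2-reduction should deliver hydride axially on the α face, anti to the pseudo-axial 6β-acetoxy group (the sense of the carvone to cis-carveol reduction), giving the 1β-alcohol, and the low temperature suppresses acetyl migration.

**Step 8**
Reactants: 11 the 1β-allylic alcohol
Product: 12 6β-acetoxy-2β,3β-epoxy-2α-methyl-5β-[1-(trifluoromethanesulfonyloxy)vinyl]cyclohexan-1β-ol
Conditions: VO(acac)2 (cat.), t-BuOOH, CH2Cl2, 0 °C to rt
Reagents that add atoms: tert-butyl hydroperoxide, CC(C)(C)OO
Why: Hydroxyl-directed vanadium-catalysed epoxidation should deliver oxygen syn to the 1β-hydroxyl and only to the ring alkene (the electron-poor alkenyl triflate is inert), setting the 2β,3β-epoxide.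

**Step 9**
Reactants: 12 the epoxy alcohol
Product: 13 1β-angeloyloxy-6β-acetoxy-2β,3β-epoxy-2α-methyl-5β-[1-(trifluoromethanesulfonyloxy)vinyl]cyclohexane
Conditions: angelic acid, 2,4,6-trichlorobenzoyl chloride, Et3N, toluene, rt; then 12, toluene, 75 °C (no DMAP)
Reagents that add atoms: angelic acid, C/C=C(/C)C(=O)O
Why: Yamaguchi-type mixed-anhydride esterification should acylate the secondary hydroxyl at the less hindered angeloyl carbonyl, and the DMAP-free protocol is chosen to avoid Z-to-E isomerisation of the acyl donor.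

**Step 10**
Reactants: 13 the epoxy diester
Product: 14 1β-angeloyloxy-6β-acetoxy-3α-chloro-2β-hydroxy-2α-methyl-5β-[1-(trifluoromethanesulfonyloxy)vinyl]cyclohexane
Conditions: LiCl, AcOH, THF, rt to 40 °C
Reagents that add atoms: lithium chloride, [Li+].[Cl-]
Why: Acid-assisted SN2 epoxide opening by chloride should occur trans-diaxially (Fürst–Plattner rule) at the secondary C3 from the α face, giving the 3α-chloride and 2β-tertiary alcohol, because attack at C2 would need a chair with the side chain and the angelate syn-diaxial and C2 is inductively deactivated by the neighbouring acyloxy group.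

**Step 11**
Reactants: 15 4-methylpent-3-en-1-ol
Product: 16 (S)-2-(3,3-dimethyloxiran-2-yl)ethan-1-ol
Conditions: ent-Shi ketone (L-series, from L-sorbose, 0.3 equiv), Oxone, K2CO3, Bu4NHSO4, borate buffer pH 10.5, MeCN/dimethoxymethane/H2O, 0 °C
Reagents that add atoms: potassium peroxymonosulfate (Oxone), [K+].[O-]S(=O)(=O)OO
Why: Shi asymmetric epoxidation: the chiral dioxirane should transfer oxygen through a spiro transition state to one face of the trisubstituted alkene, the L-configured ketone giving the (S)-epoxide, and the basic medium keeps the 3,4-epoxy alcohol from cyclising.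

**Step 12**
Reactants: 16 (S)-2-(3,3-dimethyloxiran-2-yl)ethan-1-ol
Product: 17 (S)-2-(3,3-dimethyloxiran-2-yl)acetaldehyde
Conditions: Dess–Martin periodinane, NaHCO3, CH2Cl2, 0 °C; used at once in step 13
Reagents that add atoms: none
Why: Buffered hypervalent-iodine oxidation is near-neutral and should give the β,γ-epoxy aldehyde without base-induced opening of the epoxide or loss of its stereocentre.

**Step 13**
Reactants: 14 the chlorohydrin alkenyl triflate, 17 (S)-2-(3,3-dimethyloxiran-2-yl)acetaldehyde
Product: 19 (8S)-allylic alcohol (the target lacking the side-chain angeloyl group), via alkenylchromium(III) species 18 (not isolated)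
Conditions: CrCl2, N-[2-(4-isopropyl-4,5-dihydrooxazol-2-yl)-6-methylphenyl]methanesulfonamide (Re-face-directing antipode), Et3N, THF, rt; then NiCl2 (cat.), 14, 17, rt; aq. ethylenediamine work-up
Reagents that add atoms: none
Why: Ni(0), generated from NiCl2 by Cr(II), inserts into the alkenyl C–OTf bond of 14 and transmetallates to Cr(III), and the ligand-bound alkenylchromium(III) 18 adds through a closed transition state to the aldehyde carbonyl of 17 (Nozaki–Hiyama–Kishi reaction). The closest known reaction type is the ligand-controlled Ni/Cr coupling of 2-triflyloxy- and 2-halo-1-alkenes with α-unbranched aldehydes to give 2-methylene carbinols. No ring is closed. The single new stereocentre, C8, is set by the chiral oxazoline–sulfonamide on chromium, which should expose the Re face of the aldehyde and so give the (S)-carbinol; the epoxide stereocentre β to the carbonyl and the ring stereocentres behind the alkenyl carbon are expected to exert only a weak intrinsic bias. The step needs chemoselectivity for the aldehyde over two esters, a secondary chloride, a free tertiary alcohol and a trisubstituted epoxide, which the non-basic, aldehyde-specific organochromium(III) nucleophile secures, and it needs the alkene to stay 1,1-disubstituted, which the positionally stable alkenyl–metal bond secures.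

**Step 14**
Reactants: 19 the (8S)-allylic alcohol
Product: 20 CNP0313121.1 (target)
Conditions: angelic acid, 2,4,6-trichlorobenzoyl chloride, Et3N, toluene, rt; then 19, toluene, 60–75 °C (no DMAP)
Reagents that add atoms: angelic acid, C/C=C(/C)C(=O)O
Why: Yamaguchi-type mixed-anhydride esterification should acylate the secondary allylic C8 hydroxyl while the tertiary ring hydroxyl stays free, with no stereocentre affected and DMAP-free conditions preserving the (Z)-geometry.

**Compound list**

1 | (S)-(+)-carvone, (5S)-2-methyl-5-(prop-1-en-2-yl)cyclohex-2-en-1-one | C=C(C)[C@H]1CC=C(C)C(=O)C1 | starting material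
2 | sodium cross-conjugated dienolate of 1 (C1–O−, C1=C6, C2=C3) | C=C(C)[C@H]1CC=C(C)C([O-])=C1.[Na+] | intermediate
3 | trans-6-hydroxycarvone, (5R,6R)-6-hydroxy-2-methyl-5-(prop-1-en-2-yl)cyclohex-2-en-1-one (6α-OH) | C=C(C)[C@H]1CC=C(C)C(=O)[C@@H]1O | intermediate
4 | 6α-(tert-butyldimethylsilyloxy)carvone (TBS ether of 3) | C=C(C)[C@H]1CC=C(C)C(=O)[C@@H]1O[Si](C)(C)C(C)(C)C | intermediate
5 | secondary ozonide of 4: 6α-(TBS-oxy)-2-methyl-5β-(3-methyl-1,2,4-trioxolan-3-yl)cyclohex-2-en-1-one (trioxolane carbon unassigned) | CC1(OCOO1)[C@H]1CC=C(C)C(=O)[C@@H]1O[Si](C)(C)C(C)(C)C | intermediate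
6 | 5β-acetyl-6α-(tert-butyldimethylsilyloxy)-2-methylcyclohex-2-en-1-one | CC(=O)[C@H]1CC=C(C)C(=O)[C@@H]1O[Si](C)(C)C(C)(C)C | intermediate
7 | potassium terminal enolate of the acetyl group of 6 | C=C([O-])[C@H]1CC=C(C)C(=O)[C@@H]1O[Si](C)(C)C(C)(C)C.[K+] | intermediate
8 | 5β-[1-(trifluoromethanesulfonyloxy)vinyl]-6α-(tert-butyldimethylsilyloxy)-2-methylcyclohex-2-en-1-one | C=C(OS(=O)(=O)C(F)(F)F)[C@H]1CC=C(C)C(=O)[C@@H]1O[Si](C)(C)C(C)(C)C | intermediate
9 | 5β-[1-(trifluoromethanesulfonyloxy)vinyl]-6α-hydroxy-2-methylcyclohex-2-en-1-one | C=C(OS(=O)(=O)C(F)(F)F)[C@H]1CC=C(C)C(=O)[C@@H]1O | intermediate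
10 | 6β-acetoxy-5β-[1-(trifluoromethanesulfonyloxy)vinyl]-2-methylcyclohex-2-en-1-one (acetate cis to the side chain) | C=C(OS(=O)(=O)C(F)(F)F)[C@H]1CC=C(C)C(=O)[C@H]1OC(C)=O | intermediate
11 | 6β-acetoxy-2-methyl-5β-[1-(trifluoromethanesulfonyloxy)vinyl]cyclohex-2-en-1β-ol | C=C(OS(=O)(=O)C(F)(F)F)[C@H]1CC=C(C)[C@@H](O)[C@H]1OC(C)=O | intermediate
12 | 6β-acetoxy-2β,3β-epoxy-2α-methyl-5β-[1-(trifluoromethanesulfonyloxy)vinyl]cyclohexan-1β-ol | C=C(OS(=O)(=O)C(F)(F)F)[C@H]1C[C@H]2O[C@@]2(C)[C@@H](O)[C@H]1OC(C)=O | intermediate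
13 | 1β-angeloyloxy-6β-acetoxy-2β,3β-epoxy-2α-methyl-5β-[1-(trifluoromethanesulfonyloxy)vinyl]cyclohexane | C=C(OS(=O)(=O)C(F)(F)F)[C@H]1C[C@H]2O[C@@]2(C)[C@@H](OC(=O)/C(C)=C\C)[C@H]1OC(C)=O | intermediate
14 | 1β-angeloyloxy-6β-acetoxy-3α-chloro-2β-hydroxy-2α-methyl-5β-[1-(trifluoromethanesulfonyloxy)vinyl]cyclohexane | C=C(OS(=O)(=O)C(F)(F)F)[C@H]1C[C@H](Cl)[C@@](C)(O)[C@@H](OC(=O)/C(C)=C\C)[C@H]1OC(C)=O | intermediate
15 | 4-methylpent-3-en-1-ol | CC(C)=CCCO | starting material
16 | (S)-2-(3,3-dimethyloxiran-2-yl)ethan-1-ol | OCC[C@@H]1OC1(C)C | intermediate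
17 | (S)-2-(3,3-dimethyloxiran-2-yl)acetaldehyde | O=CC[C@@H]1OC1(C)C | intermediate
18 | alkenylchromium(III) species from 14 (chiral ligand on chromium omitted) | C=C([Cr](Cl)Cl)[C@H]1C[C@H](Cl)[C@@](C)(O)[C@@H](OC(=O)/C(C)=C\C)[C@H]1OC(C)=O | intermediate
19 | (8S)-allylic alcohol: target skeleton with free C8 hydroxyl, (S)-epoxide, ring chlorohydrin, 1β-angelate and 6β-acetate | C=C([C@H](C[C@@H]1OC1(C)C)O)[C@H]1C[C@H](Cl)[C@@](C)(O)[C@@H](OC(=O)/C(C)=C\C)[C@H]1OC(C)=O | intermediate
20 | CNP0313121.1 | C=C([C@H](C[C@@H]1OC1(C)C)OC(=O)/C(C)=C\C)[C@H]1C[C@H](Cl)[C@@](C)(O)[C@@H](OC(=O)/C(C)=C\C)[C@H]1OC(C)=O | target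

**Step count.** Total: 14 steps. Longest linear sequence: 12 steps (steps 1–10, 13, 14).

**Steps most likely to fail**

Step 13. Oxidative addition and transmetallation of the hindered, α-branched alkenyl triflate may be slow. The β,γ-epoxy aldehyde could then decay by amine- or chromium(III)-induced opening of the epoxide and β-elimination before it is captured, and the ligand may impose too little facial bias. The fallback introduces the epoxide last. It sets out from 15 and 14: buffered Dess–Martin oxidation of 15 should give 4-methylpent-3-enal F1, which is coupled with 14 under the same Ni/Cr conditions to the diene alcohol F2. Angeloylation as in step 14 gives the triene diester F3. Shi epoxidation with the L-series ketone at about pH 8 (stoichiometric ketone, Oxone, NaHCO3) should then epoxidise only the electron-rich trisubstituted side-chain alkene and returns to the route at 20.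

Step 6. The oxyphosphonium intermediate of the α-ketol may eliminate or enolise (leading toward aromatisation), or the basic betaine may epimerise the cis-α-acetoxy ketone back to trans. The fallback sets the cis configuration by kinetic protonation instead of SN2 inversion. It sets out from 4: LDA in THF at −78 °C should give the lithium dienolate F4. Protonation with 2,6-di-tert-butylphenol at −78 °C, anti to the pseudo-axial isopropenyl group, should give cis-6β-(tert-butyldimethylsilyloxy)carvone F5. Ozonolysis through the ozonide F6 gives the methyl ketone F7. KHMDS forms the potassium enolate F8, and PhNTf2 converts it to the alkenyl triflate F9. HF·pyridine frees the cis-6β-hydroxy enone F10, and acetylation (Ac2O, pyridine) returns to the route at 10.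

Step 9. Acyl transfer to the hindered C1 hydroxyl, next to the quaternary epoxide carbon, may be slow. Isomerisation of the activated angeloyl donor to the tigloyl isomer and 6-to-1 acetyl migration at 75 °C could then overtake it. The fallback builds the angelate by Z-selective olefination. It sets out from 12: esterification with 2-[bis(2,2,2-trifluoroethoxy)phosphoryl]propanoic acid (DIC, cat. DMAP, CH2Cl2, 0 °C) should give the phosphonopropionate ester F11. KHMDS and 18-crown-6 in THF at −78 °C give its potassium carbanion F12, and acetaldehyde in a Still–Gennari olefination should return the (Z)-2-methylbut-2-enoate, rejoining the route at 13.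

**Further compounds**

F1 | step 13 | 4-methylpent-3-enal | CC(C)=CCC=O
F2 | step 13 | (8S)-allylic alcohol with 4-methylpent-3-enyl-derived side chain (10,11-alkene in place of the epoxide) | C=C([C@H](CC=C(C)C)O)[C@H]1C[C@H](Cl)[C@@](C)(O)[C@@H](OC(=O)/C(C)=C\C)[C@H]1OC(C)=O
F3 | step 13 | 10,11-deoxy analogue of the target (side-chain alkene, both angelates in place) | C=C([C@H](CC=C(C)C)OC(=O)/C(C)=C\C)[C@H]1C[C@H](Cl)[C@@](C)(O)[C@@H](OC(=O)/C(C)=C\C)[C@H]1OC(C)=O
F4 | step 6 | lithium dienolate of 4 (C1–O−, C1=C6 bearing the silyloxy group) | C=C(C)[C@H]1CC=C(C)C([O-])=C1O[Si](C)(C)C(C)(C)C.[Li+]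
F5 | step 6 | cis-6β-(tert-butyldimethylsilyloxy)carvone | C=C(C)[C@H]1CC=C(C)C(=O)[C@H]1O[Si](C)(C)C(C)(C)C
F6 | step 6 | secondary ozonide of F5 | CC1(OCOO1)[C@H]1CC=C(C)C(=O)[C@H]1O[Si](C)(C)C(C)(C)C
F7 | step 6 | 5β-acetyl-6β-(tert-butyldimethylsilyloxy)-2-methylcyclohex-2-en-1-one | CC(=O)[C@H]1CC=C(C)C(=O)[C@H]1O[Si](C)(C)C(C)(C)C
F8 | step 6 | potassium terminal enolate of F7 | C=C([O-])[C@H]1CC=C(C)C(=O)[C@H]1O[Si](C)(C)C(C)(C)C.[K+]
F9 | step 6 | 5β-[1-(trifluoromethanesulfonyloxy)vinyl]-6β-(tert-butyldimethylsilyloxy)-2-methylcyclohex-2-en-1-one | C=C(OS(=O)(=O)C(F)(F)F)[C@H]1CC=C(C)C(=O)[C@H]1O[Si](C)(C)C(C)(C)C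
F10 | step 6 | 5β-[1-(trifluoromethanesulfonyloxy)vinyl]-6β-hydroxy-2-methylcyclohex-2-en-1-one | C=C(OS(=O)(=O)C(F)(F)F)[C@H]1CC=C(C)C(=O)[C@H]1O
F11 | step 9 | 1β-O-{2-[bis(2,2,2-trifluoroethoxy)phosphoryl]propanoyl} ester of 12 (phosphonate α-carbon unassigned) | C=C(OS(=O)(=O)C(F)(F)F)[C@H]1C[C@H]2O[C@@]2(C)[C@@H](OC(=O)C(C)P(=O)(OCC(F)(F)F)OCC(F)(F)F)[C@H]1OC(C)=O
F12 | step 9 | potassium carbanion of F11 | C=C(OS(=O)(=O)C(F)(F)F)[C@H]1C[C@H]2O[C@@]2(C)[C@@H](OC(=O)[C-](C)P(=O)(OCC(F)(F)F)OCC(F)(F)F)[C@H]1OC(C)=O.[K+]
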